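(The data come from a simulation with constants of no real substance, and the scatter is random.)

A small charge of reagent, 1.00 per substrate in this flask against 2.00 on Monday, looks like a stop. Suppose one reagent makes a target and two make an over-reacted product. Then, in the balance of reagent in this flask, a charge used to its end leaves as much over-reacted product as substrate. That balance carries no time, so the clock has to come from the runs.

| setting | Monday's | Wednesday's | flask |
|---|---|---|---|
| substrate | 0.85 M | 1.7 M | 1.7 M |
| reagent in the second phase | 1.7 M | 3.4 M | 1.70 M |
| remark | run made earlier | run made earlier |  |
| time |  |  | 2.0 h |
| volume of the second phase over the first |  |  | 2.0 |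

| run | time / h | target / % |
|---|---|---|
| Monday's | 0.200 | 51 |
| Monday's | 0.417 | 58 |
| Monday's | 1.00 | 39 |
| Monday's | 2.50 | 20 |
| Wednesday's | 0.667 | 41 |
| Wednesday's | 1.33 | 26 |
| Wednesday's | 2.00 | 17 |
| Wednesday's | 2.50 | 16 |

(each reading ± 2 percentage points)

- in the second phase: reagent in the second phase; everything else is in the first
- charges count per volume of the first phase; a concentration in a rate is the amount of a species over the volume of its own phase; every rate counts per litre of the first phase
- the earlier runs hold the two phases in the same ratio of volumes as the flask asked about

- alder: doubling the transfer coefficient of the reagent in the second phase, all else as stated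
- maple: doubling the amount of reagent in the second phase, all else as stated

- how much target there is at 2.0 h, in percent of the substrate charged
- the change that raises the amount of target at 2.0 h, in percent of the substrate charged most ("none" if none brings more than 2 percentage points) (alder / maple / none)
- amount of target at 2.0 h, in percent of the substrate charged, after alder

Monday's run has this flask's reagent charge, and its target falls from 39 % at 1.00 h to 20 % at 2.50 h. The fade, the logarithm of that fall over the hours between, is 0.445 /h. Carried from Monday's reading at 1.00 h to 2.0 h, it gives 25.0 %.

The weak link is Monday's substrate, half of this flask's. Wednesday's run has this flask's substrate but twice its reagent, and it fades at 0.513 /h, which gives 23.3 % from the same reading. That gap is about one reading's scatter, so 25.0 % stands. Maple is Wednesday's charge, which read 17 % at 2.00 h, lower than that figure. Alder quickens the transfer, and Monday's readings show the target already falling by 1.00 h, so this reckoning keeps alder near 25.0 % and answers none.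

The forecast says 59 %, none, and 60 % after alder, holding that the flask “stops where reagent runs out”. Its figure stands higher than this one.

The flask gives 27.5 %, with none as the best change and 27.4 % after alder.

    reagent in the reaction phase ⇌ dormant form (K = 0.730, k = 0.185 /h)
    target ⇌ isomer of the product (K = 0.680, k = 0.185 /h)
    reagent in the reaction phase ⇌ reagent in the second phase, rate k3*([reagent in the reaction phase] - [reagent in the second phase]/K3) per volume of the first phase (partition coefficient = 0.330, kL = 28.8 /h)
    substrate + reagent in the reaction phase ⇌ target (K = 4.70 /M, k = 7.84 /M/h)
    reagent in the reaction phase + target → over-reacted product (k = 1.16 /M/h)

At 1.00 h the flask held 38.6 % target, level with Monday's reading, and the fade carries that to 24.7 %.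

A second flask with 0.68 M of substrate and the same reagent charge gets 25.0 % from the fade on Monday's reading, and its computed result is 24.9 %.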